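**Plan**
- Retrosynthesis: the ester C3–O bond is cut first, then the side-chain bond C5–C1' (alkenyl triflate plus alkylborane). Then C6–C7, C4a–C8a and N1–C8a are cut together, which opens both rings to an acyclic sulfonamido β-keto ester and acrolein.
- Enabling feature: in the carbocycle (C4a–C5–C6–C7–C8–C8a) a carbonyl at C5 makes both flanking carbons, C4a and C6, nucleophilic, and C7–C8–C8a is an acrolein unit. N1 hangs on the four-atom tether N1–C2–C3–C4 from C4a, so the enone formed by the annulation closes the piperidine ring by 6-endo addition.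
- Forward order: acyclic chain 7 → carbocycle, then piperidine ring in the same pot → decarboxylation → C5 enol triflate → sp2–sp3 coupling with the side chain → hydrogenation → exchange of the N-protecting group → esterification → deprotection.
- Stereochemistry: C2 and C3 come from asymmetric aminohydroxylation of ethyl crotonate. C8a and C4a are relayed from C2 (axial methyl next to the N-sulfonyl group, then protonation on the open face). C5 is set by hydrogenation from the convex face, and C5' comes from (R)-2-propyloxirane.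
- Helpers: the tert-butyl ester on C6 (directs the Michael step) and the N-tosyl group (acidifies N–H, enforces the chair) are removed in steps 7 and 13.

Key step: step 6

Remark (assumption): compound 2 is carried on after recrystallization to a single enantiomer, and (R)-2-propyloxirane (15) is taken as a purchasable enantiopure epoxide.

**Route**

Step 1
Reactants: 1 ethyl (E)-but-2-enoate
Product: 2 ethyl (2S,3R)-2-hydroxy-3-(tosylamino)butanoate
Conditions: TsN(Cl)Na·3H2O, K2OsO2(OH)4 (4 mol %), (DHQD)2PHAL (5 mol %), tBuOH/H2O (1:1), rt; recrystallization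
Reagents that add atoms: chloramine-T, [Na+].Cc1ccc(cc1)S(=O)(=O)[N-]Cl; water, O
Why: Sharpless asymmetric aminohydroxylation adds N and O to the same face of the (E)-alkene with nitrogen at the β-carbon, so the threo relationship of C2/C3 follows from the alkene geometry and the (2S,3R) sense from the dihydroquinidine ligand, and crystallization should remove residual minor enantiomer.

Step 2
Reactants: 2 ethyl (2S,3R)-2-hydroxy-3-(tosylamino)butanoate
Product: 3 ethyl (2S,3R)-2-(benzyloxy)-3-(tosylamino)butanoate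
Conditions: benzyl 2,2,2-trichloroacetimidate, TfOH (5 mol %), CH2Cl2/cyclohexane, 0 °C → rt
Reagents that add atoms: benzyl 2,2,2-trichloroacetimidate, N=C(OCc1ccccc1)C(Cl)(Cl)Cl
Why: Acid-catalysed O-benzylation with the trichloroacetimidate etherifies the secondary alcohol without base, so the acidic sulfonamide N–H is not alkylated and the α-stereocenter is not epimerized.

Step 3
Reactants: 3 ethyl (2S,3R)-2-(benzyloxy)-3-(tosylamino)butanoate
Product: 5 methyl (2E,4R,5R)-4-(benzyloxy)-5-(tosylamino)hex-2-enoate, via α-benzyloxy aldehyde 4 (not isolated)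
Conditions: iBu2AlH (2.2 equiv), CH2Cl2, −78 °C; then Ph3P=CHCO2Me, MeOH, −78 °C → rt
Reagents that add atoms: methyl (triphenylphosphoranylidene)acetate, COC(=O)C=P(c1ccccc1)(c1ccccc1)c1ccccc1
Why: Partial reduction of the α-alkoxy ester gives a chelated aluminium hemiacetal that releases the aldehyde only as the stabilized ylide is added (one-pot reduction/Wittig olefination), which avoids handling the epimerizable aldehyde; the alkene geometry is irrelevant because the double bond is reduced next.

Step 4
Reactants: 5 methyl (2E,4R,5R)-4-(benzyloxy)-5-(tosylamino)hex-2-enoate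
Product: 6 methyl (4R,5R)-4-(benzyloxy)-5-(tosylamino)hexanoate
Conditions: H2 (1 atm), Pt/C (5 %), EtOAc, rt
Reagents that add atoms: none
Why: Heterogeneous hydrogenation over platinum saturates the disubstituted enoate alkene while the allylic benzyl ether and the sulfonamide remain, hydrogenolysis being much slower on platinum than on palladium.

Step 5
Reactants: 6 methyl (4R,5R)-4-(benzyloxy)-5-(tosylamino)hexanoate
Product: 7 tert-butyl (6R,7R)-6-(benzyloxy)-3-oxo-7-(tosylamino)octanoate
Conditions: tert-butyl acetate, LiN(iPr)2 (3.5 equiv), THF, −78 °C; then 6, −78 → −20 °C; aq. NH4Cl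
Reagents that add atoms: tert-butyl acetate, CC(=O)OC(C)(C)C
Why: Crossed Claisen condensation: the excess lithium enolate of tert-butyl acetate acylates at the methyl ester (directly or through the N-tosyl lactam that the sulfonamide anion can form, both paths giving 7), and the product is protected as its enolate until the quench.

Step 6
Reactants: 7 tert-butyl (6R,7R)-6-(benzyloxy)-3-oxo-7-(tosylamino)octanoate; 8 acrolein
Product: 11 tert-butyl (2R,3R,4aR,8aR)-3-(benzyloxy)-5-hydroxy-2-methyl-1-tosyl-1,2,3,4,4a,7,8,8a-octahydroquinoline-6-carboxylate (enol form of the β-keto ester), via Michael adduct 9 (not isolated), via cyclohexenone 10 (not isolated)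
Conditions: 8 (1.2 equiv), Et3N (0.1 equiv), iPrOH, 0 °C; then LiOH·H2O (1.1 equiv), H2O, rt
Reagents that add atoms: none
Why: Triethylamine-catalysed Michael addition of the doubly activated C6 methylene of 7 to acrolein forms C6–C7 (adduct 9); LiOH then drives the intramolecular aldol condensation of the C4a enolate with the aldehyde carbon, which forms C4a–C8a as enone 10, and the tosylamide anion finally adds to C8a, after which proton transfer leaves the hydrogen-bonded enol of the β-keto ester. The closest known reaction type is the hydroxide-promoted Robinson annulation/intramolecular aza-Michael domino of tosylamide-tethered β-keto esters with enals, which gives cis-5-oxodecahydroquinolines. The carbocycle closes by a 6-(enolendo)-exo-trig aldol addition followed by dehydration, and the piperidine ring closes by a 6-endo-trig conjugate addition. C8a is controlled by C2: in the chair transition state the C2 methyl group is axial to escape allylic 1,3-strain with the N-sulfonyl group (C3–OBn is then equatorial), while the C8a–C8 bond must stay in the enone plane and so ends equatorial, which places H8a on the face of the methyl group; C4a is set by protonation of the resulting enolate on the face opposite the pseudo-axial C8a–N bond, which gives the cis ring fusion. The step needs C-alkylation at C6 only and a kinetic ring closure: the tert-butyl ester makes C6 the only carbon acidic enough for the amine-catalysed Michael step (the sulfonamide stays protonated there), and tautomerization of the product to the C5=C6 enol removes the C5 ketone that a retro-aza-Michael opening would need.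

Step 7
Reactants: 11 tert-butyl (2R,3R,4aR,8aR)-3-(benzyloxy)-5-hydroxy-2-methyl-1-tosyl-1,2,3,4,4a,7,8,8a-octahydroquinoline-6-carboxylate
Product: 13 (2R,3R,4aR,8aR)-3-(benzyloxy)-2-methyl-1-tosyloctahydroquinolin-5(1H)-one, via β-keto acid 12 (not isolated)
Conditions: TFA/CH2Cl2 (1:1), rt; concentrate; toluene, 80 °C
Reagents that add atoms: none
Why: Acidolysis of the tert-butyl ester and thermal decarboxylation of the β-keto acid through its cyclic transition state give the ketone without base, so neither retro-aza-Michael opening nor C4a epimerization should be triggered.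

Step 8
Reactants: 13 (2R,3R,4aR,8aR)-3-(benzyloxy)-2-methyl-1-tosyloctahydroquinolin-5(1H)-one
Product: 14 (2R,3R,4aR,8aR)-3-(benzyloxy)-2-methyl-1-tosyl-1,2,3,4,4a,7,8,8a-octahydroquinolin-5-yl trifluoromethanesulfonate
Conditions: KN(SiMe3)2 (1.1 equiv), THF, −78 °C; PhNTf2, −78 → 0 °C
Reagents that add atoms: N-phenylbis(trifluoromethanesulfonimide), FC(F)(F)S(=O)(=O)N(c1ccccc1)S(=O)(=O)C(F)(F)F
Why: Kinetic deprotonation by the hindered amide base removes a proton from the unhindered C6 methylene, not from the ring-fusion methine C4a (which would open the ring by β-elimination of the sulfonamide), and O-triflation of the enolate gives the C5=C6 enol triflate.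

Step 9
Reactants: 15 (R)-2-propyloxirane
Product: 16 (R)-oct-7-en-4-ol
Conditions: CH2=CHCH2MgBr (1.3 equiv), CuI (10 mol %), THF, −30 → 0 °C; aq. NH4Cl
Reagents that add atoms: allylmagnesium bromide, C=CC[Mg]Br
Why: Copper-catalysed SN2 opening of the terminal epoxide by the allyl Grignard reagent occurs at the unsubstituted carbon, so the C–O stereocenter (the future C5') is not touched.

Step 10
Reactants: 16 (R)-oct-7-en-4-ol
Product: 17 (R)-tert-butyldimethyl(oct-7-en-4-yloxy)silane
Conditions: TBSCl, imidazole, DMF, rt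
Reagents that add atoms: tert-butyldimethylsilyl chloride, CC(C)(C)[Si](C)(C)Cl
Why: Imidazole-mediated silylation of the secondary alcohol installs an ether that survives hydroboration, palladium coupling, hydrogenation and dissolving-metal reduction and is removed with acid at the end.

Step 11
Reactants: 14 (2R,3R,4aR,8aR)-3-(benzyloxy)-2-methyl-1-tosyl-1,2,3,4,4a,7,8,8a-octahydroquinolin-5-yl trifluoromethanesulfonate; 17 (R)-tert-butyldimethyl(oct-7-en-4-yloxy)silane
Product: 19 (2R,3R,4aS,8aR)-3-(benzyloxy)-5-[(5R)-5-(tert-butyldimethylsilyloxy)octyl]-2-methyl-1-tosyl-1,2,3,4,4a,7,8,8a-octahydroquinoline, via alkylborane 18 (not isolated)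
Conditions: 17, 9-BBN-H, THF, 0 °C → rt; then 14, Pd(dppf)Cl2 (5 mol %), K3PO4 (3 M aq.), DMF, 50 °C
Reagents that add atoms: none
Why: B-alkyl Suzuki–Miyaura coupling: anti-Markovnikov hydroboration of the terminal alkene gives the primary alkylborane, which after activation by phosphate transmetallates to the alkenylpalladium species formed by oxidative addition of zerovalent palladium into the C5–OTf bond, and reductive elimination forms C5–C1' with the ring alkene in place.

Step 12
Reactants: 19 (2R,3R,4aS,8aR)-3-(benzyloxy)-5-[(5R)-5-(tert-butyldimethylsilyloxy)octyl]-2-methyl-1-tosyl-1,2,3,4,4a,7,8,8a-octahydroquinoline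
Product: 20 (2R,3R,4aS,5S,8aR)-5-[(5R)-5-(tert-butyldimethylsilyloxy)octyl]-2-methyl-1-tosyldecahydroquinolin-3-ol
Conditions: H2 (4 atm), Pd(OH)2/C, EtOAc/EtOH (4:1), rt
Reagents that add atoms: none
Why: Heterogeneous hydrogenation should add hydrogen to the trisubstituted C5=C6 alkene from the convex face of the cis-fused bicycle (the face of H4a and H8a, opposite the axial N-tosyl group and the piperidine ring), which sets C5 with H5 cis to H4a, and the same catalyst cleaves the benzyl ether by hydrogenolysis while silyl ether and sulfonamide remain.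

Step 13
Reactants: 20 (2R,3R,4aS,5S,8aR)-5-[(5R)-5-(tert-butyldimethylsilyloxy)octyl]-2-methyl-1-tosyldecahydroquinolin-3-ol
Product: 22 tert-butyl (2R,3R,4aS,5S,8aR)-5-[(5R)-5-(tert-butyldimethylsilyloxy)octyl]-3-hydroxy-2-methyloctahydroquinoline-1(2H)-carboxylate, via secondary amine 21 (not isolated)
Conditions: NaC10H8 (from Na and naphthalene), DME, −78 °C; H2O; then Boc2O, NaHCO3, THF/H2O, 40 °C
Reagents that add atoms: di-tert-butyl dicarbonate, CC(C)(C)OC(=O)OC(=O)OC(C)(C)C
Why: Single-electron reduction of the arenesulfonyl group by the naphthalene radical anion cleaves the S–N bond (reductive desulfonylation) without touching the silyl ether, and the liberated amine is acylated by Boc2O in preference to the secondary alcohol (carbamate formation).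

Step 14
Reactants: 22 tert-butyl (2R,3R,4aS,5S,8aR)-5-[(5R)-5-(tert-butyldimethylsilyloxy)octyl]-3-hydroxy-2-methyloctahydroquinoline-1(2H)-carboxylate; 23 (E)-oct-2-enoic acid
Product: 24 (2R,3R,4aS,5S,8aR)-1-(tert-butoxycarbonyl)-5-[(5R)-5-(tert-butyldimethylsilyloxy)octyl]-2-methyldecahydroquinolin-3-yl (E)-oct-2-enoate
Conditions: 23, EDC·HCl, DMAP, CH2Cl2, 0 °C → rt
Reagents that add atoms: none
Why: Carbodiimide/DMAP (Steglich) esterification acylates the only free hydroxyl (C3–OH), nitrogen being blocked as the carbamate, with retention at C3 and without moving the (E)-double bond of the acid.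

Step 15
Reactants: 24 (2R,3R,4aS,5S,8aR)-1-(tert-butoxycarbonyl)-5-[(5R)-5-(tert-butyldimethylsilyloxy)octyl]-2-methyldecahydroquinolin-3-yl (E)-oct-2-enoate
Product: 25 (2R,3R,4aS,5S,8aR)-5-[(5R)-5-hydroxyoctyl]-2-methyldecahydroquinolin-3-yl (E)-oct-2-enoate
Conditions: TFA/CH2Cl2/H2O (10:10:1), 0 °C → rt; aq. NaHCO3
Reagents that add atoms: none
Why: Acidolysis removes the Boc group and hydrolyses the secondary silyl ether in one operation while the conjugated ester is stable to acid, and basification liberates the free amine.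

**Compound list**
1 | ethyl (E)-but-2-enoate | C/C=C/C(=O)OCC | starting material
2 | ethyl (2S,3R)-2-hydroxy-3-(tosylamino)butanoate | C[C@@H](NS(=O)(=O)c1ccc(C)cc1)[C@H](O)C(=O)OCC | intermediate
3 | ethyl (2S,3R)-2-(benzyloxy)-3-(tosylamino)butanoate | C[C@@H](NS(=O)(=O)c1ccc(C)cc1)[C@H](OCc1ccccc1)C(=O)OCC | intermediate
4 | (2S,3R)-2-(benzyloxy)-3-(tosylamino)butanal | C[C@@H](NS(=O)(=O)c1ccc(C)cc1)[C@H](OCc1ccccc1)C=O | intermediate
5 | methyl (2E,4R,5R)-4-(benzyloxy)-5-(tosylamino)hex-2-enoate | C[C@@H](NS(=O)(=O)c1ccc(C)cc1)[C@H](OCc1ccccc1)/C=C/C(=O)OC | intermediate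
6 | methyl (4R,5R)-4-(benzyloxy)-5-(tosylamino)hexanoate | C[C@@H](NS(=O)(=O)c1ccc(C)cc1)[C@H](OCc1ccccc1)CCC(=O)OC | intermediate
7 | tert-butyl (6R,7R)-6-(benzyloxy)-3-oxo-7-(tosylamino)octanoate | C[C@@H](NS(=O)(=O)c1ccc(C)cc1)[C@H](OCc1ccccc1)CCC(=O)CC(=O)OC(C)(C)C | intermediate
8 | acrolein (prop-2-enal) | C=CC=O | starting material
9 | tert-butyl (6R,7R)-6-(benzyloxy)-3-oxo-2-(3-oxopropyl)-7-(tosylamino)octanoate (C2 epimers) | C[C@@H](NS(=O)(=O)c1ccc(C)cc1)[C@H](OCc1ccccc1)CCC(=O)C(CCC=O)C(=O)OC(C)(C)C | intermediate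
10 | tert-butyl 3-[(2R,3R)-2-(benzyloxy)-3-(tosylamino)butyl]-2-oxocyclohex-3-ene-1-carboxylate (C1 epimers) | C[C@@H](NS(=O)(=O)c1ccc(C)cc1)[C@H](OCc1ccccc1)CC1=CCCC(C(=O)OC(C)(C)C)C1=O | intermediate
11 | tert-butyl (2R,3R,4aR,8aR)-3-(benzyloxy)-5-hydroxy-2-methyl-1-tosyl-1,2,3,4,4a,7,8,8a-octahydroquinoline-6-carboxylate | c1ccccc1CO[C@@H]1C[C@H]2C(O)=C(C(=O)OC(C)(C)C)CC[C@H]2N(S(=O)(=O)c2ccc(C)cc2)[C@@H]1C | intermediate
12 | (2R,3R,4aR,8aR)-3-(benzyloxy)-5-hydroxy-2-methyl-1-tosyl-1,2,3,4,4a,7,8,8a-octahydroquinoline-6-carboxylic acid | c1ccccc1CO[C@@H]1C[C@H]2C(O)=C(C(=O)O)CC[C@H]2N(S(=O)(=O)c2ccc(C)cc2)[C@@H]1C | intermediate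
13 | (2R,3R,4aR,8aR)-3-(benzyloxy)-2-methyl-1-tosyloctahydroquinolin-5(1H)-one | c1ccccc1CO[C@@H]1C[C@H]2C(=O)CCC[C@H]2N(S(=O)(=O)c2ccc(C)cc2)[C@@H]1C | intermediate
14 | (2R,3R,4aR,8aR)-3-(benzyloxy)-2-methyl-1-tosyl-1,2,3,4,4a,7,8,8a-octahydroquinolin-5-yl trifluoromethanesulfonate | c1ccccc1CO[C@@H]1C[C@H]2C(OS(=O)(=O)C(F)(F)F)=CCC[C@H]2N(S(=O)(=O)c2ccc(C)cc2)[C@@H]1C | intermediate
15 | (R)-2-propyloxirane | CCC[C@@H]1CO1 | starting material
16 | (R)-oct-7-en-4-ol | C=CCC[C@H](O)CCC | intermediate
17 | (R)-tert-butyldimethyl(oct-7-en-4-yloxy)silane | C=CCC[C@H](O[Si](C)(C)C(C)(C)C)CCC | intermediate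
18 | 9-[(5R)-5-(tert-butyldimethylsilyloxy)octyl]-9-borabicyclo[3.3.1]nonane | B1(CCCC[C@H](O[Si](C)(C)C(C)(C)C)CCC)C2CCCC1CCC2 | intermediate
19 | (2R,3R,4aS,8aR)-3-(benzyloxy)-5-[(5R)-5-(tert-butyldimethylsilyloxy)octyl]-2-methyl-1-tosyl-1,2,3,4,4a,7,8,8a-octahydroquinoline | c1ccccc1CO[C@@H]1C[C@H]2C(CCCC[C@H](O[Si](C)(C)C(C)(C)C)CCC)=CCC[C@H]2N(S(=O)(=O)c2ccc(C)cc2)[C@@H]1C | intermediate
20 | (2R,3R,4aS,5S,8aR)-5-[(5R)-5-(tert-butyldimethylsilyloxy)octyl]-2-methyl-1-tosyldecahydroquinolin-3-ol | O[C@@H]1C[C@H]2[C@@H](CCCC[C@H](O[Si](C)(C)C(C)(C)C)CCC)CCC[C@H]2N(S(=O)(=O)c2ccc(C)cc2)[C@@H]1C | intermediate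
21 | (2R,3R,4aS,5S,8aR)-5-[(5R)-5-(tert-butyldimethylsilyloxy)octyl]-2-methyldecahydroquinolin-3-ol | O[C@@H]1C[C@H]2[C@@H](CCCC[C@H](O[Si](C)(C)C(C)(C)C)CCC)CCC[C@H]2N[C@@H]1C | intermediate
22 | tert-butyl (2R,3R,4aS,5S,8aR)-5-[(5R)-5-(tert-butyldimethylsilyloxy)octyl]-3-hydroxy-2-methyloctahydroquinoline-1(2H)-carboxylate | O[C@@H]1C[C@H]2[C@@H](CCCC[C@H](O[Si](C)(C)C(C)(C)C)CCC)CCC[C@H]2N(C(=O)OC(C)(C)C)[C@@H]1C | intermediate
23 | (E)-oct-2-enoic acid | CCCCC/C=C/C(=O)O | starting material
24 | (2R,3R,4aS,5S,8aR)-1-(tert-butoxycarbonyl)-5-[(5R)-5-(tert-butyldimethylsilyloxy)octyl]-2-methyldecahydroquinolin-3-yl (E)-oct-2-enoate | CCCCC/C=C/C(=O)O[C@@H]1C[C@H]2[C@@H](CCCC[C@H](O[Si](C)(C)C(C)(C)C)CCC)CCC[C@H]2N(C(=O)OC(C)(C)C)[C@@H]1C | intermediate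
25 | (2R,3R,4aS,5S,8aR)-5-[(5R)-5-hydroxyoctyl]-2-methyldecahydroquinolin-3-yl (E)-oct-2-enoate | CCCCC/C=C/C(=O)O[C@@H]1C[C@H]2[C@@H](CCCC[C@H](O)CCC)CCC[C@H]2N[C@@H]1C | target

**Step count**
Total: 15 steps. Longest linear sequence: 13 steps (steps 1–8 and 11–15); steps 9–10 make the side-chain fragment.

**Steps most likely to fail**

Step 6. Reversible retro-aza-Michael opening and re-closure under hydroxide may erode the kinetic relationship between C2 and C8a or the cis ring fusion, and acrolein may oligomerize or add twice at C6.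

Step 12. Palladium may move the double bond into the C4a–C5 position before reduction, which would scramble the ring fusion, or the facial selectivity at C5 may be insufficient. The fallback sets out from 19 and returns at 20; it reduces the alkene by radical hydrogen-atom transfer without a metal surface. Mn(dpm)3 (catalytic), PhSiH3 and tBuOOH in iPrOH generate the tertiary C5 radical, which should take up hydrogen from the open convex face to give the saturated benzyl ether F1. A separate hydrogenolysis (H2, Pd(OH)2/C, EtOAc) then removes only the benzyl group and gives 20.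

Step 8. Deprotonation may compete at C4a, with β-elimination of the sulfonamide (ring opening) or epimerization of the ring fusion, or the regioisomeric enol triflate may form. The fallback sets out from 13 (and 17) and returns at 19; it adds the side chain as a weakly basic organocerium reagent and makes the alkene by dehydration. Hydroboration of 17 to 18 and brominolysis (Br2, NaOMe) give the silyloxy bromide F2. Magnesium converts it into the Grignard reagent F3, which in the presence of CeCl3 (THF, −78 °C) adds to the C5 carbonyl of 13 to give the tertiary alcohol F4. Dehydration with MeO2CN(−)SO2N(+)Et3 (Burgess reagent) gives 19 together with its exocyclic alkene isomer F5, and both alkenes are taken through step 12 to 20.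

**Further compounds**
F1 | step 12 | (2R,3R,4aS,5S,8aR)-3-(benzyloxy)-5-[(5R)-5-(tert-butyldimethylsilyloxy)octyl]-2-methyl-1-tosyldecahydroquinoline | c1ccccc1CO[C@@H]1C[C@H]2[C@@H](CCCC[C@H](O[Si](C)(C)C(C)(C)C)CCC)CCC[C@H]2N(S(=O)(=O)c2ccc(C)cc2)[C@@H]1C
F2 | step 8 | (R)-[(8-bromooctan-4-yl)oxy](tert-butyl)dimethylsilane | BrCCCC[C@H](O[Si](C)(C)C(C)(C)C)CCC
F3 | step 8 | [(5R)-5-(tert-butyldimethylsilyloxy)octyl]magnesium bromide | Br[Mg]CCCC[C@H](O[Si](C)(C)C(C)(C)C)CCC
F4 | step 8 | (2R,3R,4aR,8aR)-3-(benzyloxy)-5-[(5R)-5-(tert-butyldimethylsilyloxy)octyl]-2-methyl-1-tosyldecahydroquinolin-5-ol (C5 epimers) | c1ccccc1CO[C@@H]1C[C@H]2C(O)(CCCC[C@H](O[Si](C)(C)C(C)(C)C)CCC)CCC[C@H]2N(S(=O)(=O)c2ccc(C)cc2)[C@@H]1C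
F5 | step 8 | (2R,3R,4aS,8aR)-3-(benzyloxy)-5-[(5R)-5-(tert-butyldimethylsilyloxy)octylidene]-2-methyl-1-tosyldecahydroquinoline | c1ccccc1CO[C@@H]1C[C@H]2C(=CCCC[C@H](O[Si](C)(C)C(C)(C)C)CCC)CCC[C@H]2N(S(=O)(=O)c2ccc(C)cc2)[C@@H]1C
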